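**Retrosynthetic overview**
1. 22 ⇐ 3-oxo-labdane 19. The C3 carbonyl comes off last (reduction, then Barton–McCombie). The reduction is enzymatic and accepts only one enantiomer.
2. 19 ⇐ acyclic β-keto ester 18 in one oxidative radical cascade that copies the cyclase. C4–C5 closes ring A first and C10–C9 closes ring B second. Loss of Me3Si+ from C17 (nature loses H+) gives the 8(17)-alkene.
3. 18 ⇐ 13 + dimethyl 3-oxopentanedioate. A Carroll rearrangement makes C1–C2 and the C5=C10 alkene, and C4 is then methylated.
4. 13 ⇐ 10 + 2-bromoallyl alcohol (NHK; brings C10, C1 and C20–O). 10 ⇐ 5 + (2-bromoallyl)trimethylsilane (NHK, then a Claisen rearrangement makes C6–C7 and the C8=C9 allylsilane).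
5. 5 ⇐ 3-bromobutenolide + allyl alcohol (Heck). The butenolide ring is bought as furan-2(5H)-one and carried unprotected.

Assumption: labdane numbering (C1–C20) is used for chain and ring positions, and compounds made as racemates are drawn as the enantiomer that leads to the target, which is (4S,5R,9S,10S).

**Step 1**
Reactants: 1 furan-2(5H)-one
Product: 3 3-bromofuran-2(5H)-one, via dibromolactone 2 (not isolated)
Conditions: Br2, Et2O, reflux; then Et3N, 0 °C
Reagents that add atoms: bromine BrBr
Why: Bromination–dehydrobromination: anti addition of Br2 to the conjugated alkene is followed by E1cB loss of HBr (acidic α-H, β-bromide), which gives the α-bromobutenolide and leaves no stereocentre.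

**Step 2**
Reactants: 3 3-bromofuran-2(5H)-one; 4 prop-2-en-1-ol (allyl alcohol)
Product: 5 3-(2-oxo-2,5-dihydrofuran-3-yl)propanal
Conditions: Pd(OAc)2 (5 mol %), Bu4NCl, NaHCO3, DMF, 45 °C
Reagents that add atoms: none
Why: Heck reaction under Jeffery conditions: the alkenylpalladium species adds to the terminal carbon of allyl alcohol and β-hydride elimination towards the carbinol gives an enol that tautomerises to the aldehyde, so C12, C11 and the C9 aldehyde arrive in one step.

**Step 3**
Reactants: 5 3-(2-oxo-2,5-dihydrofuran-3-yl)propanal; 6 (2-bromoprop-2-en-1-yl)trimethylsilane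
Product: 7 3-{3-hydroxy-4-[(trimethylsilyl)methyl]pent-4-en-1-yl}furan-2(5H)-one (racemic)
Conditions: CrCl2 (4 equiv), NiCl2 (2 mol %), DMF, rt; aqueous work-up
Reagents that add atoms: none
Why: Nozaki–Hiyama–Kishi coupling: the nickel-catalysed alkenylchromium reagent adds only to the aldehyde and leaves the butenolide alone, and the new C9 carbinol centre is racemic and is erased in step 4.

**Step 4**
Reactants: 7 allylic alcohol from step 3; 8 ethyl vinyl ether
Product: 10 (Z)-7-(2-oxo-2,5-dihydrofuran-3-yl)-4-[(trimethylsilyl)methyl]hept-4-enal, via allyl vinyl ether 9 (not isolated)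
Conditions: Pd(OCOCF3)2 (1 mol %), 4,7-diphenyl-1,10-phenanthroline, Et3N, ethyl vinyl ether (solvent), rt; evaporate; toluene, 125 °C, sealed tube
Reagents that add atoms: none
Why: Vinyl-ether exchange then Claisen rearrangement through a chair transition state with the C11 chain equatorial (an axial chain would clash with CH2SiMe3), which makes C6–C7 and fixes C7 trans to C11 on the C8=C9 allylsilane, the geometry that later places the C9 side chain equatorial.

**Step 5**
Reactants: 10 aldehyde from step 4; 11 2-bromoprop-2-en-1-ol
Product: 12 3-{(Z)-7-hydroxy-8-(hydroxymethyl)-4-[(trimethylsilyl)methyl]nona-3,8-dien-1-yl}furan-2(5H)-one (racemic at the carbinol C5)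
Conditions: 11 (3 equiv), CrCl2 (6 equiv), NiCl2 (2 mol %), DMF, rt; aqueous work-up
Reagents that add atoms: none
Why: A second Nozaki–Hiyama–Kishi coupling, which tolerates the free hydroxyl, allylsilane and butenolide, brings in C10, C1 and the oxygenated C20, and its racemic C5 carbinol centre is erased in step 7.

**Step 6**
Reactants: 12 diol from step 5
Product: 13 primary (C20) monoacetate of 12 (racemic)
Conditions: AcCl (1.05 equiv), 2,4,6-collidine, CH2Cl2, −78 °C
Reagents that add atoms: acetyl chloride CC(=O)Cl
Why: Kinetically selective esterification: at low temperature with a hindered base the open primary allylic alcohol is acetylated much faster than the flanked secondary one, which installs the C20 acetate of the target and leaves the C5 hydroxyl free.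

**Step 7**
Reactants: 13 monoacetate from step 6; 14 dimethyl 3-oxopentanedioate
Product: 17 methyl (6Z,10Z)-6-(acetoxymethyl)-3-oxo-13-(2-oxo-2,5-dihydrofuran-3-yl)-10-[(trimethylsilyl)methyl]trideca-6,10-dienoate, via mixed 3-oxoglutarate ester 15 (not isolated), via beta-keto acid 16 (not isolated)
Conditions: 14 (3 equiv), toluene, 110 °C, 4 Å MS; then xylenes, 140 °C
Reagents that add atoms: none
Why: Thermal transesterification through an acylketene, then Carroll rearrangement ([3,3] shift of the allyl β-keto ester enol in a chair with the C6 chain equatorial) and decarboxylation, makes C1–C2 and gives the C5=C10 alkene with C6 trans to C1 and cis to CH2OAc.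

**Step 8**
Reactants: 17 β-keto ester from step 7
Product: 18 methyl (6Z,10Z)-6-(acetoxymethyl)-2-methyl-3-oxo-13-(2-oxo-2,5-dihydrofuran-3-yl)-10-[(trimethylsilyl)methyl]trideca-6,10-dienoate (racemic at C4)
Conditions: K2CO3 (1.1 equiv), MeI (1.05 equiv), acetone, rt
Reagents that add atoms: iodomethane CI
Why: C-alkylation of a β-keto ester enolate: K2CO3 deprotonates only the doubly activated C4 methylene (acetate, butenolide and allylsilane are inert to it), and the racemic, labile C4 centre becomes planar in step 9.

**Step 9**
Reactants: 18 α-methyl β-keto ester from step 8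
Product: 19 (±)-methyl 20-acetoxy-3-oxolabda-8(17),13-dien-16,15-olid-19-oate
Conditions: Mn(OAc)3·2H2O (2.2 equiv), Cu(OAc)2·H2O (10 mol %), KOAc (2 equiv), degassed AcOH (0.02 M), 35 °C
Reagents that add atoms: none
Why: Proposed new method: Mn(OAc)3 oxidises the enol to the electrophilic C4 radical, which closes ring A 6-endo on C5 and then ring B 6-endo on C9 through a chair–chair array (opposed ketone and ester dipoles put CO2Me axial, the equatorial C6 chain gives the trans fusion with CH2OAc axial, and the alkene geometry puts the C11 chain equatorial, so C4, C5, C10 and C9 are set relative to one another, as a racemate), while the β-acetoxy C10 radical resists oxidation long enough to cyclise and the β-silyl C8 radical is oxidised at once and loses Me3Si+ to give only the 8(17)-alkene before it can add to the butenolide; the closest known reaction types are the Mn(OAc)3/Cu(OAc)2 oxidative free-radical polyene cyclisation of α-alkyl β-keto esters and the Mn(OAc)3- or (NH4)2Ce(NO3)6-mediated allylation of 1,3-dicarbonyls with allylsilanes.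

**Step 10**
Reactants: 19 racemic ketone from step 9
Product: 20 methyl (3S)-20-acetoxy-3β-hydroxylabda-8(17),13-dien-16,15-olid-19-oate (single enantiomer)
Conditions: ketoreductase (enantiomer-selective hit from a commercial KRED panel), NADP+ (cat.), 2-propanol, pH 7 phosphate buffer/DMSO 9:1, 30 °C, stopped at 50 % conversion; chromatography
Reagents that add atoms: none
Why: Enzymatic kinetic resolution by ketoreductase reduction: the enzyme accepts only the enantiomer with the steroid-like A/B configuration and delivers hydride to the α face to give the equatorial 3β alcohol, so separation from the untouched mirror-image ketone fixes the absolute configuration at C4, C5, C9 and C10.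

**Step 11**
Reactants: 20 alcohol from step 10
Product: 21 3β-O-(imidazol-1-ylthiocarbonyl) derivative of 20
Conditions: 1,1'-thiocarbonyldiimidazole (3 equiv), DMAP (cat.), 1,2-dichloroethane, 70 °C
Reagents that add atoms: 1,1'-thiocarbonyldiimidazole S=C(n1ccnc1)n1ccnc1
Why: Thiocarbonyl transfer to the only free hydroxyl (first half of the Barton–McCombie sequence) runs under neutral conditions that spare acetate, ester, butenolide and exocyclic alkene and touch no stereocentre.

**Step 12**
Reactants: 21 thiocarbonylimidazolide from step 11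
Product: 22 methyl 20-acetoxylabda-8(17),13-dien-16,15-olid-19-oate (target, CNP0104712.1)
Conditions: Bu3SnH (1.5 equiv), AIBN (cat.), toluene, 90 °C
Reagents that add atoms: none
Why: Barton–McCombie deoxygenation: the stannyl radical adds to C=S, the C3–O bond fragments, and the secondary C3 radical, which has no alkene within cyclisation reach, takes H from Bu3SnH, so the C3 centre vanishes and the four remaining stereocentres stay untouched.

**Compound list**
1 | furan-2(5H)-one | O=C1OCC=C1 | starting material
2 | trans-3,4-dibromodihydrofuran-2(3H)-one (racemic) | O=C1OCC(Br)C1Br | intermediate (not isolated)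
3 | 3-bromofuran-2(5H)-one | O=C1OCC=C1Br | intermediate
4 | prop-2-en-1-ol | C=CCO | starting material
5 | 3-(2-oxo-2,5-dihydrofuran-3-yl)propanal | O=CCCC1=CCOC1=O | intermediate
6 | (2-bromoprop-2-en-1-yl)trimethylsilane | C=C(Br)C[Si](C)(C)C | starting material
7 | 3-{3-hydroxy-4-[(trimethylsilyl)methyl]pent-4-en-1-yl}furan-2(5H)-one (racemic) | C=C(C[Si](C)(C)C)C(O)CCC1=CCOC1=O | intermediate
8 | ethyl vinyl ether | C=COCC | starting material
9 | vinyl ether of 7 | C=COC(CCC1=CCOC1=O)C(=C)C[Si](C)(C)C | intermediate (not isolated)
10 | (Z)-7-(2-oxo-2,5-dihydrofuran-3-yl)-4-[(trimethylsilyl)methyl]hept-4-enal | O=CCC/C(C[Si](C)(C)C)=C/CCC1=CCOC1=O | intermediate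
11 | 2-bromoprop-2-en-1-ol | C=C(Br)CO | starting material
12 | 3-{(Z)-7-hydroxy-8-(hydroxymethyl)-4-[(trimethylsilyl)methyl]nona-3,8-dien-1-yl}furan-2(5H)-one (racemic) | C=C(CO)C(O)CC/C(C[Si](C)(C)C)=C/CCC1=CCOC1=O | intermediate
13 | primary (C20) monoacetate of 12 (racemic) | C=C(COC(C)=O)C(O)CC/C(C[Si](C)(C)C)=C/CCC1=CCOC1=O | intermediate
14 | dimethyl 3-oxopentanedioate | COC(=O)CC(=O)CC(=O)OC | starting material
15 | mixed methyl/allylic 3-oxopentanedioate of 13 | COC(=O)CC(=O)CC(=O)OC(CC/C(C[Si](C)(C)C)=C/CCC1=CCOC1=O)C(=C)COC(C)=O | intermediate (not isolated)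
16 | C2-carboxylic acid of 17 (β-keto acid after the [3,3] shift) | COC(=O)CC(=O)C(C(=O)O)C/C(COC(C)=O)=C/CC/C(C[Si](C)(C)C)=C/CCC1=CCOC1=O | intermediate (not isolated)
17 | methyl (6Z,10Z)-6-(acetoxymethyl)-3-oxo-13-(2-oxo-2,5-dihydrofuran-3-yl)-10-[(trimethylsilyl)methyl]trideca-6,10-dienoate | COC(=O)CC(=O)CC/C(COC(C)=O)=C/CC/C(C[Si](C)(C)C)=C/CCC1=CCOC1=O | intermediate
18 | 2-methyl derivative of 17 (racemic at C4) | COC(=O)C(C)C(=O)CC/C(COC(C)=O)=C/CC/C(C[Si](C)(C)C)=C/CCC1=CCOC1=O | intermediate
19 | (±)-methyl 20-acetoxy-3-oxolabda-8(17),13-dien-16,15-olid-19-oate; trans-decalin, 4β-axial CO2Me, 4α-CH3, 5α-H, 9α-H, 10β-CH2OAc; racemic, drawn as the useful enantiomer | C=C1CC[C@@H]2[C@](COC(C)=O)(CCC(=O)[C@]2(C)C(=O)OC)[C@H]1CCC1=CCOC1=O | intermediate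
20 | methyl (3S)-20-acetoxy-3β-hydroxylabda-8(17),13-dien-16,15-olid-19-oate | C=C1CC[C@@H]2[C@](COC(C)=O)(CC[C@H](O)[C@]2(C)C(=O)OC)[C@H]1CCC1=CCOC1=O | intermediate
21 | 3β-O-(imidazol-1-ylthiocarbonyl) derivative of 20 | C=C1CC[C@@H]2[C@](COC(C)=O)(CC[C@H](OC(=S)n3ccnc3)[C@]2(C)C(=O)OC)[C@H]1CCC1=CCOC1=O | intermediate
22 | methyl (4S,5R,9S,10S)-20-acetoxylabda-8(17),13-dien-16,15-olid-19-oate | C=C1CC[C@@H]2[C@](COC(C)=O)(CCC[C@]2(C)C(=O)OC)[C@H]1CCC1=CCOC1=O | target

**Total step count:** 12. **Longest linear sequence:** 12.

**Three steps most likely to fail**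

**Step 9 (cascade).**
- *Risks.* The allylic acetate slows the first ring closure. The allylsilane may be protodesilylated in AcOH. The C8 radical may still reach the butenolide.
- *Fallback.* This replaces oxidative initiation in acid with a redox-neutral route from a C–Br bond. It sets out from 18. The C4 enolate is brominated (BrCCl3, catalytic DBU, CH2Cl2, 0 °C) to give methyl (6Z,10Z)-6-(acetoxymethyl)-2-bromo-2-methyl-3-oxo-13-(2-oxo-2,5-dihydrofuran-3-yl)-10-[(trimethylsilyl)methyl]trideca-6,10-dienoate F1. F1 is irradiated with fac-Ir(ppy)3 (1 mol %) and 2,6-lutidine in MeCN under blue LEDs. The excited catalyst reduces the C–Br bond to the same C4 radical, and the same two ring closures follow. The oxidised catalyst (tetravalent iridium) then takes the electron from the β-silyl radical, and desilylation comes back to the route at 19.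

**Step 7 (one-pot transesterification and Carroll rearrangement).**
- *Risks.* The 140 °C needed may decompose 14. It may also allow acetyl migration in 13.
- *Fallback.* This sets out from 13 and separates the C–C bond formation from the β-keto ester synthesis. Vinyl-ether exchange as in step 4 gives the vinyl ether of 13 F2. Claisen rearrangement at 125 °C then gives (4Z,8Z)-4-(acetoxymethyl)-11-(2-oxo-2,5-dihydrofuran-3-yl)-8-[(trimethylsilyl)methyl]undeca-4,8-dienal F3. Roskamp homologation of F3 with methyl diazoacetate and SnCl2 (10 mol %) in CH2Cl2 at rt comes back to the route at 17, at the cost of one extra step.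

**Step 10 (enzymatic resolution).**
- *Risks.* No enzyme in the panel may accept this bulky ketone flanked by a quaternary carbon with useful selectivity. Esterase activity may also cut the acetate.
- *Fallback.* This sets out from 19 and separates the enantiomers physically by preparative supercritical-fluid chromatography on a chiral stationary phase. The correct enantiomer is reduced under substrate control (NaBH4, CeCl3·7H2O, MeOH, −40 °C; hydride from the open α face), which comes back to the route at 20. This path makes no new compound (F0).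

**Further compounds**
F1 | step 9 | methyl (6Z,10Z)-6-(acetoxymethyl)-2-bromo-2-methyl-3-oxo-13-(2-oxo-2,5-dihydrofuran-3-yl)-10-[(trimethylsilyl)methyl]trideca-6,10-dienoate (racemic) | COC(=O)C(C)(Br)C(=O)CC/C(COC(C)=O)=C/CC/C(C[Si](C)(C)C)=C/CCC1=CCOC1=O
F2 | step 7 | vinyl ether of 13 | C=COC(CC/C(C[Si](C)(C)C)=C/CCC1=CCOC1=O)C(=C)COC(C)=O
F3 | step 7 | (4Z,8Z)-4-(acetoxymethyl)-11-(2-oxo-2,5-dihydrofuran-3-yl)-8-[(trimethylsilyl)methyl]undeca-4,8-dienal | O=CCC/C(COC(C)=O)=C/CC/C(C[Si](C)(C)C)=C/CCC1=CCOC1=O
F0 | step 10 | none | none
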